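**Retrosynthetic overview**
1. Target 25 is the (S)-2-methylbutanoate of a 3(2H)-furanone-bridged germacranolide. The ester is put on last with inversion at C8 (Mitsunobu) from the 8α-alcohol 23, so that the 8α-oxygen can first serve as the stereocontrol element.
2. Key disconnection C6–C7. C6 is the lactone carbinol carbon (allylic to C4=C5) and C7 is the γ-carbon of the C13=C11–C12 acrylate unit. This one bond lies in both the γ-lactone ring and the ten-membered carbocycle (nine-membered through the C3–O–C10 bridge), so an intramolecular carbonyl allylation of bromo enal 19 closes both rings and sets C6 and C7 together.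
3. 19 is a monocyclic 3(2H)-furanone. The furanone comes from gold-catalysed cyclisation of α'-hydroxy ynone 12, which arises by opening γ-lactone 8 with the acetylide of enyne 10 (C1–C2 bond).
4. Lactone 8 comes from (R)-citramalic acid (C10 bought): acyl alkynylation (C7–C8 bond), hydroiodination, CBS reduction (C8 by catalysis). C12 is added later by carbonylation.
5. Ring order: furanone ring (step 7), then ten-membered carbocycle and γ-lactone together (step 14). The dioxolanone of 2–7 and the γ-lactone of 8 are temporary rings.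

Key step: step 14

Remark: germacrane numbering (C1–C15, oxygen bridge C3–O–C10) is used for the atoms; compounds 1, 3, 9 and 24 are taken as commercial; the CIP label at C7 reads S in 21 and 22 and R in 23 and 25 only because the group on O8 changes the priorities, the configuration itself is the same.

**Step 1**
Reactants: 1 (R)-citramalic acid
Product: 2 2-[(4R)-2,2,4-trimethyl-5-oxo-1,3-dioxolan-4-yl]acetic acid
Conditions: 2,2-dimethoxypropane, PPTS (cat.), 23 °C
Reagents that add atoms: 2,2-dimethoxypropane, COC(C)(C)OC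
Why: Acid-catalysed acetonide exchange should engage the α-hydroxy acid as the five-membered dioxolanone, which differentiates the two carboxyl groups and leaves the bought quaternary center C10 untouched.

**Step 2**
Reactants: 2 dioxolanone acid; 3 1-methoxy-4-[(prop-2-yn-1-yloxy)methyl]benzene
Product: 5 (5R)-5-{5-[(4-methoxyphenyl)methoxy]-2-oxopent-3-yn-1-yl}-2,2,5-trimethyl-1,3-dioxolan-4-one, via acid chloride 4 (not isolated)
Conditions: (COCl)2, DMF (cat.), CH2Cl2, 0 to 23 °C, evaporate; then 3, PdCl2(PPh3)2 (2 mol %), CuI (4 mol %), Et3N, THF, 23 °C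
Reagents that add atoms: none
Why: Acyl Sonogashira coupling of an acid chloride with a terminal alkyne should give the ynone (C7–C8 bond) under conditions that leave the dioxolanone intact.

**Step 3**
Reactants: 5 ynone
Product: 6 (5R)-5-{(3Z)-4-iodo-5-[(4-methoxyphenyl)methoxy]-2-oxopent-3-en-1-yl}-2,2,5-trimethyl-1,3-dioxolan-4-one
Conditions: NaI, AcOH, 23 °C
Reagents that add atoms: sodium iodide, [Na+].[I-]
Why: Conjugate hydroiodination of the ynone (iodide to the β-carbon C11, anti protonation at C7) should give the kinetic (Z)-β-iodo enone, with a carbonylation handle on C11 cis to C8.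

**Step 4**
Reactants: 6 (Z)-β-iodo enone
Product: 8 (3R,5S)-3-hydroxy-5-{(1Z)-2-iodo-3-[(4-methoxyphenyl)methoxy]prop-1-en-1-yl}-3-methyloxolan-2-one, via hydroxy dioxolanone 7 (not isolated)
Conditions: (R)-2-methyl-CBS-oxazaborolidine (20 mol %), BH3·SMe2, THF, −40 °C; MeOH; then PPTS (cat.), CH2Cl2, 23 °C
Reagents that add atoms: none
Why: Corey–Bakshi–Shibata reduction with the iodoalkenyl group as the large substituent should set C8 (S) by catalyst control, and the new hydroxyl then displaces acetone from the dioxolanone (translactonisation) to give the γ-lactone that ties O8 to C1.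

**Step 5**
Reactants: 9 (2Z)-3-methylpent-2-en-4-yn-1-ol
Product: 10 tert-butyl(dimethyl){[(2Z)-3-methylpent-2-en-4-yn-1-yl]oxy}silane
Conditions: TBSCl, imidazole, CH2Cl2, 23 °C
Reagents that add atoms: tert-butyl(chloro)dimethylsilane, CC(C)(C)[Si](C)(C)Cl
Why: Standard silylation of the primary allylic alcohol; the Z geometry (C6 cis to C3) that the ring needs is bought with 9.

**Step 6**
Reactants: 8 lactone; 10 silyl enyne
Product: 12 (2Z,7R,9S,10Z)-1-{[tert-butyl(dimethyl)silyl]oxy}-7,9-dihydroxy-11-iodo-12-[(4-methoxyphenyl)methoxy]-3,7-dimethyldodeca-2,10-dien-4-yn-6-one, via lithium acetylide 11 (not isolated)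
Conditions: 10 (2.3 equiv), n-BuLi (2.2 equiv), THF, −78 °C; then 8, −78 to −40 °C; aq. NH4Cl
Reagents that add atoms: none
Why: Addition of a lithium acetylide to a γ-lactone should stop at the lithium hemiketal (no α-hydrogen at quaternary C10; one equivalent is used up by the tertiary OH), so work-up releases the α'-hydroxy ynone and frees O8 in the same operation.

**Step 7**
Reactants: 12 α'-hydroxy ynone
Product: 13 (2R)-5-[(2Z)-4-{[tert-butyl(dimethyl)silyl]oxy}but-2-en-2-yl]-2-{(2S,3Z)-2-hydroxy-4-iodo-5-[(4-methoxyphenyl)methoxy]pent-3-en-1-yl}-2-methylfuran-3(2H)-one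
Conditions: (Ph3P)AuNTf2 (5 mol %), toluene, 23 °C
Reagents that add atoms: none
Why: Gold-catalysed 5-endo-dig cycloisomerisation of an α'-hydroxy ynone (tertiary C10–OH onto the activated alkyne carbon C3, then protodeauration) is an established route to 3(2H)-furanones and does not touch C10.

**Step 8**
Reactants: 13 furanone alcohol
Product: 14 (2R)-5-[(2Z)-4-{[tert-butyl(dimethyl)silyl]oxy}but-2-en-2-yl]-2-{(2S,3Z)-2-{[tert-butyl(dimethyl)silyl]oxy}-4-iodo-5-[(4-methoxyphenyl)methoxy]pent-3-en-1-yl}-2-methylfuran-3(2H)-one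
Conditions: TBSOTf, 2,6-lutidine, CH2Cl2, −78 to 0 °C
Reagents that add atoms: tert-butyldimethylsilyl trifluoromethanesulfonate, CC(C)(C)[Si](C)(C)OS(=O)(=O)C(F)(F)F
Why: Silylation of the secondary allylic alcohol blocks O8, so that the cis ester introduced next cannot close to a butenolide and O8 cannot compete for C12 in the key step.

**Step 9**
Reactants: 14 alkenyl iodide
Product: 15 methyl (2Z,4S)-4-{[tert-butyl(dimethyl)silyl]oxy}-5-{(2R)-5-[(2Z)-4-{[tert-butyl(dimethyl)silyl]oxy}but-2-en-2-yl]-2-methyl-3-oxo-2,3-dihydrofuran-2-yl}-2-{[(4-methoxyphenyl)methoxy]methyl}pent-2-enoate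
Conditions: PdCl2(PPh3)2 (5 mol %), CO (1 atm), MeOH, Et3N, DMF, 55 °C
Reagents that add atoms: carbon monoxide, [C-]#[O+]; methanol, CO
Why: Palladium-catalysed methoxycarbonylation (oxidative addition of zerovalent palladium to the C–I bond, CO insertion, methanolysis) proceeds with retention of alkene geometry and should place C12 cis to C8.

**Step 10**
Reactants: 15 PMB ether
Product: 16 methyl (2Z,4S)-4-{[tert-butyl(dimethyl)silyl]oxy}-5-{(2R)-5-[(2Z)-4-{[tert-butyl(dimethyl)silyl]oxy}but-2-en-2-yl]-2-methyl-3-oxo-2,3-dihydrofuran-2-yl}-2-(hydroxymethyl)pent-2-enoate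
Conditions: DDQ, CH2Cl2–pH 7 buffer, 0 °C
Reagents that add atoms: none
Why: Oxidative cleavage of the 4-methoxybenzyl ether should free the C13 hydroxyl while both silyl ethers stay in place.

**Step 11**
Reactants: 16 allylic alcohol
Product: 17 methyl (2E,4S)-2-(bromomethyl)-4-{[tert-butyl(dimethyl)silyl]oxy}-5-{(2R)-5-[(2Z)-4-{[tert-butyl(dimethyl)silyl]oxy}but-2-en-2-yl]-2-methyl-3-oxo-2,3-dihydrofuran-2-yl}pent-2-enoate
Conditions: CBr4, PPh3 (added last), CH2Cl2, 0 °C
Reagents that add atoms: carbon tetrabromide, BrC(Br)(Br)Br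
Why: Appel bromination of the primary allylic alcohol should give the 2-(bromomethyl)enoate without allylic transposition, since the alkene is conjugated and trisubstituted.

**Step 12**
Reactants: 17 bis-silyl ether
Product: 18 methyl (2E,4S)-2-(bromomethyl)-4-{[tert-butyl(dimethyl)silyl]oxy}-5-{(2R)-5-[(2Z)-4-hydroxybut-2-en-2-yl]-2-methyl-3-oxo-2,3-dihydrofuran-2-yl}pent-2-enoate
Conditions: HF·pyridine, pyridine, THF, 0 °C
Reagents that add atoms: none
Why: A primary allylic silyl ether is cleaved much faster than the hindered secondary one at C8 under buffered fluoride conditions.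

**Step 13**
Reactants: 18 allylic alcohol
Product: 19 methyl (2E,4S)-2-(bromomethyl)-4-{[tert-butyl(dimethyl)silyl]oxy}-5-{(2R)-2-methyl-3-oxo-5-[(2Z)-4-oxobut-2-en-2-yl]-2,3-dihydrofuran-2-yl}pent-2-enoate
Conditions: Dess–Martin periodinane, NaHCO3, CH2Cl2, 0 °C; used at once
Reagents that add atoms: none
Why: Buffered Dess–Martin oxidation is neutral and fast enough to give the (Z)-enal without Z to E isomerisation and tolerates the allylic bromide.

**Step 14**
Reactants: 19 bromo enal
Product: 22 (4Z,6R,7S,8S,10R)-8-{[tert-butyl(dimethyl)silyl]oxy}-3,10-epoxy-1-oxogermacra-2,4,11(13)-trien-12,6-olide, via allylchromium dichloride 20 (not isolated), via seco hydroxy ester 21 (not isolated)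
Conditions: CrCl2 (10 equiv), THF, 2 mM (slow addition of 19), 23 °C; aq. NH4Cl; then TsOH·H2O (cat.), CH2Cl2, 23 °C
Reagents that add atoms: none
Why: Two equivalents of CrCl2 (divalent chromium) reduce the allylic C–Br bond of 19 to the trivalent σ-allylchromium 20, whose γ-carbon C7 adds to the enal carbon C6 through a six-membered chair transition state (chromium bound to C13 and to the aldehyde oxygen), and the chromium alkoxide, or the hydroxy ester 21 after work-up, then acylates itself with the C12 methyl ester. The closest known reaction type is the chromium-mediated (Nozaki–Hiyama-type) intramolecular allylation of an enal by a 2-(bromomethyl)-2-enoate that closes the ten-membered ring of germacranolides through this same C6–C7 bond with trans-lactone formation. Ring closures: the ten-membered carbocycle (nine-membered through the furanone oxygen) by 10-exo-trig (9-exo-trig) attack on the aldehyde, the γ-lactone by 5-exo-trig acyl substitution at C12. C6 and C7 (relative): the E allyl unit (C8 trans to C13) and the aldehyde place C8 and C5 pseudo-equatorial on the chair, the arrangement in which the short C8–C9–C10 tether can bridge them, which gives the 6,7-anti adduct and hence the trans-fused lactone. C7 (absolute) is set by C8: with H8 eclipsing the C7=C11 bond (allylic 1,3-strain against the cis ester), the 8α-silyloxy group anti to the forming bond and C9 on the attacked face, the 8S ether should give the natural configuration at C7 and, through the chair, at C6, and the 10R center, which fixes the face of the furanone over which the new ring arches, is expected to act in the same sense. Selectivities needed: γ- over α-attack (inherent to allylchromium reagents), aldehyde over the vinylogous-ester carbonyl (chromium reagents are aldehyde-selective), ring closure over oligomerisation (high dilution; furanone and Z-alkene hold the two ends close), and no 1,4-elimination of O8 (a silyl ether, not an acyloxy group, sits at C8).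

**Step 15**
Reactants: 22 silyl ether
Product: 23 (4Z,6R,7R,8S,10R)-3,10-epoxy-8-hydroxy-1-oxogermacra-2,4,11(13)-trien-12,6-olide
Conditions: HF·pyridine, THF, 23 °C
Reagents that add atoms: none
Why: Acidic fluoride removes the secondary silyl ether without touching the α-methylene lactone or the furanone, both of which are base-sensitive.

**Step 16**
Reactants: 23 8α-alcohol; 24 (2S)-2-methylbutanoic acid
Product: 25 (4Z,6R,7R,8R,10R)-3,10-epoxy-8-{[(2S)-2-methylbutanoyl]oxy}-1-oxogermacra-2,4,11(13)-trien-12,6-olide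
Conditions: PPh3 and DIAD premixed, toluene, 0 °C; then 23 and 24, 0 to 23 °C
Reagents that add atoms: none
Why: Mitsunobu esterification (carboxylate displaces the alkoxyphosphonium by SN2) should invert C8 to the natural 8R (8β) ester, and the acid reacts only as a nucleophile, so its own α-stereocenter is not at risk.

**Compound list**
1 | (2R)-2-hydroxy-2-methylbutanedioic acid, (R)-citramalic acid | OC(=O)C[C@@](C)(O)C(=O)O | starting material
2 | 2-[(4R)-2,2,4-trimethyl-5-oxo-1,3-dioxolan-4-yl]acetic acid | OC(=O)C[C@@]1(C)OC(C)(C)OC1=O | intermediate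
3 | 1-methoxy-4-[(prop-2-yn-1-yloxy)methyl]benzene | C#CCOCc1ccc(OC)cc1 | starting material
4 | 2-[(4R)-2,2,4-trimethyl-5-oxo-1,3-dioxolan-4-yl]acetyl chloride | ClC(=O)C[C@@]1(C)OC(C)(C)OC1=O | intermediate
5 | (5R)-5-{5-[(4-methoxyphenyl)methoxy]-2-oxopent-3-yn-1-yl}-2,2,5-trimethyl-1,3-dioxolan-4-one | COc1ccc(COCC#CC(=O)C[C@@]2(C)OC(C)(C)OC2=O)cc1 | intermediate
6 | (5R)-5-{(3Z)-4-iodo-5-[(4-methoxyphenyl)methoxy]-2-oxopent-3-en-1-yl}-2,2,5-trimethyl-1,3-dioxolan-4-one | COc1ccc(COC/C(I)=C/C(=O)C[C@@]2(C)OC(C)(C)OC2=O)cc1 | intermediate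
7 | (5R)-5-{(2S,3Z)-2-hydroxy-4-iodo-5-[(4-methoxyphenyl)methoxy]pent-3-en-1-yl}-2,2,5-trimethyl-1,3-dioxolan-4-one | COc1ccc(COC/C(I)=C/[C@@H](O)C[C@@]2(C)OC(C)(C)OC2=O)cc1 | intermediate
8 | (3R,5S)-3-hydroxy-5-{(1Z)-2-iodo-3-[(4-methoxyphenyl)methoxy]prop-1-en-1-yl}-3-methyloxolan-2-one | COc1ccc(COC/C(I)=C/[C@@H]2C[C@@](C)(O)C(=O)O2)cc1 | intermediate
9 | (2Z)-3-methylpent-2-en-4-yn-1-ol | C#C/C(C)=C\CO | starting material
10 | tert-butyl(dimethyl){[(2Z)-3-methylpent-2-en-4-yn-1-yl]oxy}silane | C#C/C(C)=C\CO[Si](C)(C)C(C)(C)C | intermediate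
11 | lithium acetylide of 10 | [Li]C#C/C(C)=C\CO[Si](C)(C)C(C)(C)C | intermediate
12 | (2Z,7R,9S,10Z)-1-{[tert-butyl(dimethyl)silyl]oxy}-7,9-dihydroxy-11-iodo-12-[(4-methoxyphenyl)methoxy]-3,7-dimethyldodeca-2,10-dien-4-yn-6-one | CC(C)(C)[Si](C)(C)OC/C=C(/C)C#CC(=O)[C@](C)(O)C[C@H](O)/C=C(\I)COCc1ccc(OC)cc1 | intermediate
13 | (2R)-5-[(2Z)-4-{[tert-butyl(dimethyl)silyl]oxy}but-2-en-2-yl]-2-{(2S,3Z)-2-hydroxy-4-iodo-5-[(4-methoxyphenyl)methoxy]pent-3-en-1-yl}-2-methylfuran-3(2H)-one | CC(C)(C)[Si](C)(C)OC/C=C(/C)C1=CC(=O)[C@@](C)(C[C@H](O)/C=C(\I)COCc2ccc(OC)cc2)O1 | intermediate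
14 | (2R)-5-[(2Z)-4-{[tert-butyl(dimethyl)silyl]oxy}but-2-en-2-yl]-2-{(2S,3Z)-2-{[tert-butyl(dimethyl)silyl]oxy}-4-iodo-5-[(4-methoxyphenyl)methoxy]pent-3-en-1-yl}-2-methylfuran-3(2H)-one | CC(C)(C)[Si](C)(C)OC/C=C(/C)C1=CC(=O)[C@@](C)(C[C@H](O[Si](C)(C)C(C)(C)C)/C=C(\I)COCc2ccc(OC)cc2)O1 | intermediate
15 | methyl (2Z,4S)-4-{[tert-butyl(dimethyl)silyl]oxy}-5-{(2R)-5-[(2Z)-4-{[tert-butyl(dimethyl)silyl]oxy}but-2-en-2-yl]-2-methyl-3-oxo-2,3-dihydrofuran-2-yl}-2-{[(4-methoxyphenyl)methoxy]methyl}pent-2-enoate | CC(C)(C)[Si](C)(C)OC/C=C(/C)C1=CC(=O)[C@@](C)(C[C@H](O[Si](C)(C)C(C)(C)C)/C=C(\C(=O)OC)COCc2ccc(OC)cc2)O1 | intermediate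
16 | methyl (2Z,4S)-4-{[tert-butyl(dimethyl)silyl]oxy}-5-{(2R)-5-[(2Z)-4-{[tert-butyl(dimethyl)silyl]oxy}but-2-en-2-yl]-2-methyl-3-oxo-2,3-dihydrofuran-2-yl}-2-(hydroxymethyl)pent-2-enoate | CC(C)(C)[Si](C)(C)OC/C=C(/C)C1=CC(=O)[C@@](C)(C[C@H](O[Si](C)(C)C(C)(C)C)/C=C(\C(=O)OC)CO)O1 | intermediate
17 | methyl (2E,4S)-2-(bromomethyl)-4-{[tert-butyl(dimethyl)silyl]oxy}-5-{(2R)-5-[(2Z)-4-{[tert-butyl(dimethyl)silyl]oxy}but-2-en-2-yl]-2-methyl-3-oxo-2,3-dihydrofuran-2-yl}pent-2-enoate | CC(C)(C)[Si](C)(C)OC/C=C(/C)C1=CC(=O)[C@@](C)(C[C@H](O[Si](C)(C)C(C)(C)C)/C=C(\C(=O)OC)CBr)O1 | intermediate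
18 | methyl (2E,4S)-2-(bromomethyl)-4-{[tert-butyl(dimethyl)silyl]oxy}-5-{(2R)-5-[(2Z)-4-hydroxybut-2-en-2-yl]-2-methyl-3-oxo-2,3-dihydrofuran-2-yl}pent-2-enoate | OC/C=C(/C)C1=CC(=O)[C@@](C)(C[C@H](O[Si](C)(C)C(C)(C)C)/C=C(\C(=O)OC)CBr)O1 | intermediate
19 | methyl (2E,4S)-2-(bromomethyl)-4-{[tert-butyl(dimethyl)silyl]oxy}-5-{(2R)-2-methyl-3-oxo-5-[(2Z)-4-oxobut-2-en-2-yl]-2,3-dihydrofuran-2-yl}pent-2-enoate | O=C/C=C(/C)C1=CC(=O)[C@@](C)(C[C@H](O[Si](C)(C)C(C)(C)C)/C=C(\C(=O)OC)CBr)O1 | intermediate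
20 | σ-allylchromium dichloride from 19 (bromine replaced by CrCl2, trivalent chromium) | O=C/C=C(/C)C1=CC(=O)[C@@](C)(C[C@H](O[Si](C)(C)C(C)(C)C)/C=C(\C(=O)OC)C[Cr](Cl)Cl)O1 | intermediate
21 | methyl (4Z,6R,7S,8S,10R)-8-{[tert-butyl(dimethyl)silyl]oxy}-3,10-epoxy-6-hydroxy-1-oxogermacra-2,4,11(13)-trien-12-oate | C=C(C(=O)OC)[C@H]1[C@H](O)/C=C(/C)C2=CC(=O)[C@@](C)(C[C@@H]1O[Si](C)(C)C(C)(C)C)O2 | intermediate
22 | (4Z,6R,7S,8S,10R)-8-{[tert-butyl(dimethyl)silyl]oxy}-3,10-epoxy-1-oxogermacra-2,4,11(13)-trien-12,6-olide | C=C1C(=O)O[C@@H]2/C=C(/C)C3=CC(=O)[C@@](C)(C[C@H](O[Si](C)(C)C(C)(C)C)[C@@H]12)O3 | intermediate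
23 | (4Z,6R,7R,8S,10R)-3,10-epoxy-8-hydroxy-1-oxogermacra-2,4,11(13)-trien-12,6-olide | C=C1C(=O)O[C@@H]2/C=C(/C)C3=CC(=O)[C@@](C)(C[C@H](O)[C@@H]12)O3 | intermediate
24 | (2S)-2-methylbutanoic acid | CC[C@H](C)C(=O)O | starting material
25 | (4Z,6R,7R,8R,10R)-3,10-epoxy-8-{[(2S)-2-methylbutanoyl]oxy}-1-oxogermacra-2,4,11(13)-trien-12,6-olide | C=C1C(=O)O[C@@H]2/C=C(/C)C3=CC(=O)[C@@](C)(C[C@@H](OC(=O)[C@@H](C)CC)[C@@H]12)O3 | target

**Step count and risks**
Total step count: 16. Longest linear sequence: 15 steps (1–4 and 6–16, from 1); step 5 is a one-step side branch.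

Steps most likely to fail:

1. Step 14. The allylchromium may be protonated or may couple intermolecularly faster than the medium ring closes, or it may equilibrate by metallotropic shift to the Z allyl form and erode the 6,7-anti sense. The fallback sets out from 17. Palladium-catalysed borylation (B2pin2, Pd2(dba)3 cat., DMSO, 50 °C) should give the configurationally stable (E)-2-(methoxycarbonyl)allylboronate F1. Buffered HF·pyridine then frees the primary alcohol as the hydroxy allylboronate F2, and Dess–Martin oxidation gives the enal allylboronate F3. Heating F3 in dilute toluene at 80 °C, or Sc(OTf)3 (cat.) in CH2Cl2, should close the ring by intramolecular allylboration through a closed chair, the known route from 2-alkoxycarbonyl allylboronates and aldehydes to α-methylene-γ-lactones, which translates the E geometry into the anti adduct. This gives the O-boryl adduct F4; aqueous work-up and TsOH then lead through 21 back to the route at 22.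

2. Step 16. The activated 8α-oxyphosphonium may eliminate toward C7 or C9, displacement at the hindered ring carbon may be slow, and free PPh3 may add to the α-methylene lactone. The fallback sets out from 23. Chloromethanesulfonyl chloride and pyridine give the 8α-chloromethanesulfonate F5. This is displaced with inversion by cesium (2S)-2-methylbutanoate F6 (from 24 and Cs2CO3) with 18-crown-6 in toluene at 60 °C, coming back to the route at 25.

3. Step 4. Facial selectivity of the oxazaborolidine reduction may be poor, because the CH2 group that carries quaternary C10 is not much smaller than the iodoalkenyl group, and the iodo enone may lose its Z geometry. The fallback sets out from 5. Transfer hydrogenation of the ynone with RuCl[(S,S)-TsDPEN](p-cymene) and HCO2H–Et3N is expected to give the (S)-propargylic alcohol F7. NaAlH2(OCH2CH2OMe)2 in THF at 0 °C then reduces the dioxolanone to the diol and trans-hydroaluminates the alkyne under direction of the C8 alkoxide, and iodine at −78 °C gives the (Z)-iodo triol F8. TEMPO with PhI(OAc)2 oxidises the primary alcohol, and the lactol that forms with the C8 hydroxyl is oxidised on to the lactone, coming back to the route at 8.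

**Further compounds**
F1 | step 14 | methyl (2Z,4S)-4-{[tert-butyl(dimethyl)silyl]oxy}-5-{(2R)-5-[(2Z)-4-{[tert-butyl(dimethyl)silyl]oxy}but-2-en-2-yl]-2-methyl-3-oxo-2,3-dihydrofuran-2-yl}-2-[(4,4,5,5-tetramethyl-1,3,2-dioxaborolan-2-yl)methyl]pent-2-enoate | CC(C)(C)[Si](C)(C)OC/C=C(/C)C1=CC(=O)[C@@](C)(C[C@H](O[Si](C)(C)C(C)(C)C)/C=C(\C(=O)OC)CB2OC(C)(C)C(C)(C)O2)O1
F2 | step 14 | methyl (2Z,4S)-4-{[tert-butyl(dimethyl)silyl]oxy}-5-{(2R)-5-[(2Z)-4-hydroxybut-2-en-2-yl]-2-methyl-3-oxo-2,3-dihydrofuran-2-yl}-2-[(4,4,5,5-tetramethyl-1,3,2-dioxaborolan-2-yl)methyl]pent-2-enoate | OC/C=C(/C)C1=CC(=O)[C@@](C)(C[C@H](O[Si](C)(C)C(C)(C)C)/C=C(\C(=O)OC)CB2OC(C)(C)C(C)(C)O2)O1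
F3 | step 14 | methyl (2Z,4S)-4-{[tert-butyl(dimethyl)silyl]oxy}-5-{(2R)-2-methyl-3-oxo-5-[(2Z)-4-oxobut-2-en-2-yl]-2,3-dihydrofuran-2-yl}-2-[(4,4,5,5-tetramethyl-1,3,2-dioxaborolan-2-yl)methyl]pent-2-enoate | O=C/C=C(/C)C1=CC(=O)[C@@](C)(C[C@H](O[Si](C)(C)C(C)(C)C)/C=C(\C(=O)OC)CB2OC(C)(C)C(C)(C)O2)O1
F4 | step 14 | methyl (4Z,6R,7S,8S,10R)-8-{[tert-butyl(dimethyl)silyl]oxy}-3,10-epoxy-1-oxo-6-[(4,4,5,5-tetramethyl-1,3,2-dioxaborolan-2-yl)oxy]germacra-2,4,11(13)-trien-12-oate | C=C(C(=O)OC)[C@H]1[C@H](OB3OC(C)(C)C(C)(C)O3)/C=C(/C)C2=CC(=O)[C@@](C)(C[C@@H]1O[Si](C)(C)C(C)(C)C)O2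
F5 | step 16 | (4Z,6R,7S,8S,10R)-8-[(chloromethanesulfonyl)oxy]-3,10-epoxy-1-oxogermacra-2,4,11(13)-trien-12,6-olide | C=C1C(=O)O[C@@H]2/C=C(/C)C3=CC(=O)[C@@](C)(C[C@H](OS(=O)(=O)CCl)[C@@H]12)O3
F6 | step 16 | cesium (2S)-2-methylbutanoate | CC[C@H](C)C(=O)[O-].[Cs+]
F7 | step 4 | (5R)-5-{(2S)-2-hydroxy-5-[(4-methoxyphenyl)methoxy]pent-3-yn-1-yl}-2,2,5-trimethyl-1,3-dioxolan-4-one | COc1ccc(COCC#C[C@@H](O)C[C@@]2(C)OC(C)(C)OC2=O)cc1
F8 | step 4 | (2R,4S,5Z)-6-iodo-7-[(4-methoxyphenyl)methoxy]-2-methylhept-5-ene-1,2,4-triol | COc1ccc(COC/C(I)=C/[C@@H](O)C[C@@](C)(O)CO)cc1
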